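**Retrosynthetic overview**

- The target is (2S)-2,5,8-trimethyl-2-[(4R,8R)-4,8,12-trimethyltridecyl]-2H-chromen-6-ol. The plan rests on the cis C3=C4 double bond of the pyran ring (ring B): it is the ring bond farthest from the quaternary C2 and its acid-labile C2–O1 ether, and the benzene ring (ring A) is substituted at C4a, C5, C6 and C8.
- The silyl group on O6 is removed last. Before that, C3=C4 is disconnected by ring-closing metathesis of a diene with one vinyl group on C4a and one on C2; ring B is the only ring formed (step 6).
- The C2–O1 bond and the C2 stereocentre come from a palladium-catalysed asymmetric allylic etherification of a 2-vinylphenol with phytyl methyl carbonate; C4' and C8' come unchanged from natural phytol.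
- The 2-vinylphenol comes from 2,5-dimethylhydroquinone (ring A, bought) by monosilylation, ortho-formylation and methylenation.

Key step: step 6

Assumption 1: natural (2E,7R,11R)-phytol of high geometric purity is taken as the commercial material, because any Z isomer would be carried into the C2 epimer.
Assumption 2: the (S,S)-DACH-phenyl Trost ligand is taken to direct the aryloxide to the Si face of C3 of the E-configured allyl unit (giving 3S); this sense is not certain, and if the first stereochemical correlation shows the opposite, the (R,R)-ligand is used with nothing else changed.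

**Route**

Step 1
Reactants: 1 2,5-dimethylhydroquinone (2,5-dimethylbenzene-1,4-diol)
Product: 2 4-[(tert-butyldimethylsilyl)oxy]-2,5-dimethylphenol
Conditions: 1 (2 equiv), TBSCl (1 equiv), imidazole (1.2 equiv), DMF, 0 °C to rt, Ar; unreacted 1 recovered
Reagents that add atoms: tert-butyldimethylsilyl chloride, CC(C)(C)[Si](C)(C)Cl
Why: Imidazole-promoted O-silylation of a phenol; the two hydroxyls are equivalent, so running the diol in excess should hold the reaction at the monoether, which is separated from diol and bis-ether by chromatography.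

Step 2
Reactants: 2 4-[(tert-butyldimethylsilyl)oxy]-2,5-dimethylphenol
Product: 3 5-[(tert-butyldimethylsilyl)oxy]-2-hydroxy-3,6-dimethylbenzaldehyde
Conditions: anhydrous MgCl2 (2 equiv), Et3N (4 equiv), (CH2O)n (6 equiv), THF, reflux; dilute HCl work-up at 0 °C
Reagents that add atoms: paraformaldehyde (as formaldehyde), C=O
Why: Magnesium-mediated ortho-formylation of a phenol (Casnati–Skattebøl reaction): the magnesium phenoxide delivers formaldehyde to the only unsubstituted carbon ortho to the free hydroxyl, a second formaldehyde oxidises the benzylic alkoxide by hydride transfer, and the aryl silyl ether should tolerate the weakly basic, fluoride-free medium.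

Step 3
Reactants: 3 5-[(tert-butyldimethylsilyl)oxy]-2-hydroxy-3,6-dimethylbenzaldehyde
Product: 4 4-[(tert-butyldimethylsilyl)oxy]-2-ethenyl-3,6-dimethylphenol
Conditions: Ph3PCH3Br (2.6 equiv), n-BuLi (2.5 equiv), THF, 0 °C; then 3, 0 °C to rt; aq NH4Cl
Reagents that add atoms: methyltriphenylphosphonium bromide, C[P+](c1ccccc1)(c1ccccc1)c1ccccc1.[Br-]
Why: Wittig methylenation of a salicylaldehyde: one equivalent of ylide is spent on the phenol, the rest converts the hindered phenoxide-aldehyde into the styrene, and generating the ylide with n-BuLi leaves no free alkoxide that could attack the silyl ether.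

Step 4
Reactants: 5 (2E,7R,11R)-phytol
Product: 6 methyl (2E,7R,11R)-3,7,11,15-tetramethylhexadec-2-en-1-yl carbonate
Conditions: ClCO2Me (1.5 equiv), pyridine (3 equiv), CH2Cl2, 0 °C
Reagents that add atoms: methyl chloroformate, COC(=O)Cl
Why: Acylation of a primary allylic alcohol with a chloroformate; the alkene geometry and the C7 and C11 stereocentres are not touched.

Step 5
Reactants: 4 4-[(tert-butyldimethylsilyl)oxy]-2-ethenyl-3,6-dimethylphenol; 6 methyl (2E,7R,11R)-3,7,11,15-tetramethylhexadec-2-en-1-yl carbonate
Product: 7 tert-butyl(3-ethenyl-2,5-dimethyl-4-{[(3S,7R,11R)-3,7,11,15-tetramethylhexadec-1-en-3-yl]oxy}phenoxy)dimethylsilane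
Conditions: Pd2(dba)3·CHCl3 (2.5 mol %), (S,S)-DACH-phenyl Trost ligand (7.5 mol %), CH2Cl2 (0.1 M), 0 °C to rt, Ar; stopped when 6 is consumed
Reagents that add atoms: none
Why: Palladium-catalysed asymmetric allylic etherification of a phenol (Tsuji–Trost reaction with a Trost ligand), a known route to tertiary aryl allyl ethers from trisubstituted allylic carbonates: zerovalent palladium ionises the carbonate to the allyl complex with the chain syn, the released methoxide deprotonates 4, and the aryloxide attacks the more substituted terminus inside the chiral pocket, the ligand selecting the Si face of C3 to set 3S while C7 and C11 are spectators.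

Step 6
Reactants: 7 tert-butyl(3-ethenyl-2,5-dimethyl-4-{[(3S,7R,11R)-3,7,11,15-tetramethylhexadec-1-en-3-yl]oxy}phenoxy)dimethylsilane
Product: 8 tert-butyldimethyl({(2S)-2,5,8-trimethyl-2-[(4R,8R)-4,8,12-trimethyltridecyl]-2H-chromen-6-yl}oxy)silane
Conditions: second-generation Grubbs catalyst (H2IMes)(PCy3)Cl2Ru=CHPh (5 mol %), degassed CH2Cl2 (0.005 M), 40 °C, Ar sweep to remove ethylene
Reagents that add atoms: none
Why: The ruthenium benzylidene exchanges onto one of the two monosubstituted alkenes (most likely the vinyl on C4a), the new carbene adds across the other vinyl group to a ruthenacyclobutane, and cycloreversion gives the chromene and Ru=CH2, which leaves as ethylene. The closest known reaction is the ring-closing metathesis of allyl and α,α-disubstituted allyl 2-vinylphenyl ethers to 2H-chromenes. Ring B is closed as a six-membered oxacycle by forming C3=C4, and the ring size enforces the cis geometry. No stereocentre is formed; C2 keeps the configuration from step 5 because the neutral medium cannot ionise the tertiary, doubly allylic C2–O1 bond. The selectivity needed is ring closure over intermolecular cross-metathesis, which high dilution, the ortho placement of the two alkenes and the quaternary C2 in the tether should secure. Aromatic Claisen rearrangement is no outlet at 40 °C, since C8, C4a and C6 all carry substituents.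

Step 7
Reactants: 8 tert-butyldimethyl({(2S)-2,5,8-trimethyl-2-[(4R,8R)-4,8,12-trimethyltridecyl]-2H-chromen-6-yl}oxy)silane
Product: 9 (2S)-2,5,8-trimethyl-2-[(4R,8R)-4,8,12-trimethyltridecyl]-2H-chromen-6-ol
Conditions: Bu4NF (1.2 equiv), AcOH (1.3 equiv), THF, 0 °C, Ar; degassed work-up
Reagents that add atoms: none
Why: Fluoride cleavage of an aryl silyl ether; the acetic acid buffer protonates the electron-rich phenoxide as it forms, limiting air oxidation, and is too weak to ionise the C2–O1 bond or affect the C3=C4 alkene.

**Compound list**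

1 | 2,5-dimethylhydroquinone | Cc1cc(O)c(C)cc1O | starting material
2 | 4-[(tert-butyldimethylsilyl)oxy]-2,5-dimethylphenol | Cc1cc(O[Si](C)(C)C(C)(C)C)c(C)cc1O | intermediate
3 | 5-[(tert-butyldimethylsilyl)oxy]-2-hydroxy-3,6-dimethylbenzaldehyde | Cc1cc(O[Si](C)(C)C(C)(C)C)c(C)c(C=O)c1O | intermediate
4 | 4-[(tert-butyldimethylsilyl)oxy]-2-ethenyl-3,6-dimethylphenol | Cc1cc(O[Si](C)(C)C(C)(C)C)c(C)c(C=C)c1O | intermediate
5 | (2E,7R,11R)-phytol | CC(C)CCC[C@@H](C)CCC[C@@H](C)CCC/C(C)=C/CO | starting material
6 | methyl (2E,7R,11R)-3,7,11,15-tetramethylhexadec-2-en-1-yl carbonate | CC(C)CCC[C@@H](C)CCC[C@@H](C)CCC/C(C)=C/COC(=O)OC | intermediate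
7 | tert-butyl(3-ethenyl-2,5-dimethyl-4-{[(3S,7R,11R)-3,7,11,15-tetramethylhexadec-1-en-3-yl]oxy}phenoxy)dimethylsilane | Cc1cc(O[Si](C)(C)C(C)(C)C)c(C)c(C=C)c1O[C@@](C)(CCC[C@H](C)CCC[C@H](C)CCCC(C)C)C=C | intermediate
8 | tert-butyldimethyl({(2S)-2,5,8-trimethyl-2-[(4R,8R)-4,8,12-trimethyltridecyl]-2H-chromen-6-yl}oxy)silane | Cc1cc(O[Si](C)(C)C(C)(C)C)c(C)c2c1O[C@@](C)(CCC[C@H](C)CCC[C@H](C)CCCC(C)C)C=C2 | intermediate
9 | (2S)-2,5,8-trimethyl-2-[(4R,8R)-4,8,12-trimethyltridecyl]-2H-chromen-6-ol | Cc1cc(O)c(C)c2c1O[C@@](C)(CCC[C@H](C)CCC[C@H](C)CCCC(C)C)C=C2 | target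

**Step count**

Total steps: 7. Longest linear sequence: 6 (steps 1, 2, 3, 5, 6, 7 from 2,5-dimethylhydroquinone).

**Steps most likely to fail**

1. Step 5. The di-ortho-substituted aryloxide may attack the primary allyl terminus and give the linear phytyl ether. Face selection on the E-configured allyl unit may be incomplete, and the C3 epimer cannot be removed by ordinary chromatography, so it would persist into 9. The product may also be re-ionised by zerovalent palladium. The fallback sets out from phytol 5 and phenol 4 and returns at 7, fixing C3 by reagent control and transferring it stereospecifically: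
   - Sharpless asymmetric epoxidation of 5 (Ti(OiPr)4, L-(+)-diethyl tartrate, t-BuOOH, 4 Å sieves, CH2Cl2, −20 °C) should give [(2S,3S)-3-methyl-3-[(4R,8R)-4,8,12-trimethyltridecyl]oxiran-2-yl]methanol F1.
   - I2, PPh3 and imidazole convert it into (2R,3S)-2-(iodomethyl)-3-methyl-3-[(4R,8R)-4,8,12-trimethyltridecyl]oxirane F2.
   - Activated zinc dust in refluxing EtOH opens the epoxide by reductive β-elimination to (3S,7R,11R)-3,7,11,15-tetramethylhexadec-1-en-3-ol F3; the C3–O bond is never broken.
   - n-BuLi then ClCO2Me gives methyl (3S,7R,11R)-3,7,11,15-tetramethylhexadec-1-en-3-yl carbonate F4.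
   - The sodium aryloxide of 4 (from NaN(SiMe3)2) with RhCl(PPh3)3 and P(OMe)3 in THF should substitute F4 at the branched position with net retention, giving 7. This is a rhodium-catalysed enantiospecific allylic etherification, a reaction practised with ortho-disubstituted phenoxides on secondary carbonates and with carbon nucleophiles on tertiary ones, so its use here is an extension.

2. Step 6. Both alkenes are hindered (the styrene has two ortho substituents, the other vinyl sits on a quaternary carbon), so catalyst loading may be slow, and catalyst decay and oligomerisation may overtake ring closure. The fallback sets out from aldehyde 3 and returns at 8 by relay ring-closing metathesis: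
   - Wittig reaction of 3 with hex-5-en-1-yltriphenylphosphonium bromide and NaN(SiMe3)2 gives 4-[(tert-butyldimethylsilyl)oxy]-2-(hepta-1,6-dien-1-yl)-3,6-dimethylphenol F5.
   - Etherification with 6 as in step 5 gives tert-butyl(3-(hepta-1,6-dien-1-yl)-2,5-dimethyl-4-{[(3S,7R,11R)-3,7,11,15-tetramethylhexadec-1-en-3-yl]oxy}phenoxy)dimethylsilane F6.
   - The second-generation Grubbs catalyst loads on the unhindered terminal alkene of the relay chain, expels cyclopentene and is thereby placed on the benzylic carbon, from which closure onto the C2 vinyl group gives 8.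

3. Step 2. The silyl group may be transferred to methoxide or magnesium phenoxide at reflux, or the reaction may stall at the hydroxymethyl stage. The fallback sets out from 1 and returns at 3 by reversing the order:
   - The unprotected diol 1 is formylated (MgCl2, Et3N, limiting (CH2O)n, THF, reflux) to 2,5-dihydroxy-3,6-dimethylbenzaldehyde F7.
   - TBSCl and imidazole at 0 °C then silylate the C5 hydroxyl selectively, because the C2 hydroxyl is hydrogen-bonded to the aldehyde and more hindered, giving 3.

**Further compounds**

F1 | step 5 | [(2S,3S)-3-methyl-3-[(4R,8R)-4,8,12-trimethyltridecyl]oxiran-2-yl]methanol | OC[C@@H]1O[C@@]1(C)CCC[C@H](C)CCC[C@H](C)CCCC(C)C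
F2 | step 5 | (2R,3S)-2-(iodomethyl)-3-methyl-3-[(4R,8R)-4,8,12-trimethyltridecyl]oxirane | IC[C@@H]1O[C@@]1(C)CCC[C@H](C)CCC[C@H](C)CCCC(C)C
F3 | step 5 | (3S,7R,11R)-3,7,11,15-tetramethylhexadec-1-en-3-ol | O[C@@](C)(CCC[C@H](C)CCC[C@H](C)CCCC(C)C)C=C
F4 | step 5 | methyl (3S,7R,11R)-3,7,11,15-tetramethylhexadec-1-en-3-yl carbonate | COC(=O)O[C@@](C)(CCC[C@H](C)CCC[C@H](C)CCCC(C)C)C=C
F5 | step 6 | 4-[(tert-butyldimethylsilyl)oxy]-2-(hepta-1,6-dien-1-yl)-3,6-dimethylphenol | Cc1cc(O[Si](C)(C)C(C)(C)C)c(C)c(C=CCCCC=C)c1O
F6 | step 6 | tert-butyl(3-(hepta-1,6-dien-1-yl)-2,5-dimethyl-4-{[(3S,7R,11R)-3,7,11,15-tetramethylhexadec-1-en-3-yl]oxy}phenoxy)dimethylsilane | Cc1cc(O[Si](C)(C)C(C)(C)C)c(C)c(C=CCCCC=C)c1O[C@@](C)(CCC[C@H](C)CCC[C@H](C)CCCC(C)C)C=C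
F7 | step 2 | 2,5-dihydroxy-3,6-dimethylbenzaldehyde | Cc1cc(O)c(C)c(C=O)c1O
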